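**Retrosynthetic overview**

1. The target comes from its 4‑O‑methyl ether by a final SN2 demethylation. The 7E,9E‑diene is cut at the sp2–sp2 bond into an (E)‑alkenyl iodide and the (E)‑alkenylalane made by Zr‑catalysed carboalumination of 3‑(pent‑4‑ynyl)furan.
2. The exocyclic Z‑alkene is cut into the C5 anion of 4‑methoxy‑3‑methylfuran‑2(5H)‑one and an aldehyde (vinylogous aldol, then E1cB elimination).
3. Both aldehyde‑derived ends go back to C2‑symmetric (2S,6S)‑2,6‑dimethylheptanedial, whose homotopic ends are told apart by one mono‑Takai olefination; the dial comes from a bis‑anilide.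
4. Key disconnection: both C–CH3 bonds at the two stereocentres, made in one operation by a two‑fold enantioconvergent NiCl2/Pybox coupling of a rac/meso 2,6‑dibromopimelic bis‑amide with MeZnCl. The amide α‑carbon is used as an electrophile (enolonium equivalent), the reverse of enolate + MeI.
5. Rings: neither ring is built. The furan enters as 3‑bromofuran and the butenolide as 3‑methyltetronic acid.

Assumption: (S)‑i‑Pr‑Pybox is taken to give the S centres in the key step; this is checked by optical‑rotation correlation on the first run and the ligand antipode is used if the sign is opposite.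
Assumption: heptanedioyl dichloride, N‑benzylaniline, 3‑methyltetronic acid, (5‑chloropent‑1‑yn‑1‑yl)trimethylsilane, 3‑bromofuran, MeZnCl (THF solution) and Cp2Zr(H)Cl are bought.

**Route**

Step 1
Reactants: 1 heptanedioyl dichloride (pimeloyl chloride); 2 N‑benzylaniline (2 equiv)
Product: 4 N1,N7‑dibenzyl‑2,6‑dibromo‑N1,N7‑diphenylheptanediamide (rac/meso mixture), via 2,6-dibromoheptanedioyl dichloride 3 (not isolated)
Conditions: Br2 (2.1 equiv), neat, 85 °C, then excess Br2 and HBr removed in vacuo; then 2 (2.2 equiv in all, one molecule per acyl chloride end), pyridine (2.5 equiv), CH2Cl2, 0 °C → rt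
Reagents that add atoms: bromine, BrBr; N‑benzylaniline (second equivalent of 2), C(Nc1ccccc1)c1ccccc1
Why: Two‑fold α‑bromination of the diacyl chloride through its enols (Hell–Volhard–Zelinsky type), then two‑fold Schotten–Baumann‑type amidation in which each COCl end takes up one molecule of 2; the stereoisomer mixture does not matter because both C–Br centres are erased in step 2.

Step 2
Reactants: 4 N1,N7‑dibenzyl‑2,6‑dibromo‑N1,N7‑diphenylheptanediamide
Product: 5 (2S,6S)‑N1,N7‑dibenzyl‑2,6‑dimethyl‑N1,N7‑diphenylheptanediamide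
Conditions: MeZnCl (3.0 equiv, 2 M in THF; one CH3 per C–Br), NiCl2·glyme (20 mol %), (S)‑i‑Pr‑Pybox (26 mol %), DMI/THF, 0 °C, 24 h; minor meso diamide removed by recrystallisation (preparative HPLC if needed)
Reagents that add atoms: methylzinc chloride, C[Zn]Cl
Why: Proposed new method: each α‑bromo amide carbon serves as an enolonium equivalent (electrophilic α‑carbon joined to a nucleophilic methyl); a low‑valent (pybox)Ni–CH3 species abstracts bromine to give a planar α‑amido radical, so rac and meso 4 converge, the radical is captured by the chiral (pybox)Ni–CH3 complex and C–CH3 reductive elimination sets each centre under catalyst control (methyl has no β‑hydrogen, so β‑hydride loss on the nucleophile side is impossible), and the two‑fold reaction amplifies selectivity (90 % ee per event gives about 99 % ee for S,S‑5 once the roughly 10 % meso isomer is removed); closest known reaction type: enantioconvergent Negishi coupling of racemic N‑benzyl‑N‑phenyl α‑bromo amides with primary alkylzinc halides under NiCl2·glyme/i‑Pr‑Pybox in DMI/THF, in which this electrophile class is standard and only the methyl nucleophile and the two‑fold use are new.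

Step 3
Reactants: 5 (2S,6S)‑N1,N7‑dibenzyl‑2,6‑dimethyl‑N1,N7‑diphenylheptanediamide
Product: 6 (2S,6S)‑2,6‑dimethylheptanedial
Conditions: Cp2Zr(H)Cl (2.6 equiv), THF, rt, 20 min; then H2O/silica gel; used crude at once
Reagents that add atoms: water, O
Why: Hydrozirconation of each tertiary amide C=O (amide‑to‑aldehyde reduction by Cp2Zr(H)Cl) gives a zirconated N,O‑acetal that collapses to an iminium ion, hydrolysed on work‑up to the aldehyde without over‑reduction and, under these neutral conditions, without α‑epimerisation.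

Step 4
Reactants: 6 (2S,6S)‑2,6‑dimethylheptanedial
Product: 7 (2S,6S,7E)‑8‑iodo‑2,6‑dimethyloct‑7‑enal
Conditions: CHI3 (1.0 equiv), CrCl2 (6 equiv), THF/dioxane, 0 °C; 6 used in twofold excess (2.0 equiv), unreacted 6 recovered
Reagents that add atoms: iodoform, IC(I)I
Why: Takai olefination: the CHI(CrCl2)2 species adds to one CHO and eliminates to the E‑iodoalkene under non‑basic conditions (no epimerisation); the two ends of C2‑symmetric 6 are homotopic, so mono‑olefination gives a single compound and only the yield is statistical.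

Step 5
Reactants: 8 3‑methyltetronic acid (4‑hydroxy‑3‑methylfuran‑2(5H)‑one)
Product: 9 4‑methoxy‑3‑methylfuran‑2(5H)‑one
Conditions: Me2SO4, K2CO3, acetone, reflux
Reagents that add atoms: dimethyl sulfate, COS(=O)(=O)OC
Why: Williamson‑type O‑methylation of the vinylogous acid (pKa about 4) at the 4‑oxygen, the usual outcome for 3‑substituted tetronic acids.

Step 6
Reactants: 9 4‑methoxy‑3‑methylfuran‑2(5H)‑one; 7 (2S,6S,7E)‑8‑iodo‑2,6‑dimethyloct‑7‑enal
Product: 13 (5Z)‑5‑[(2S,6S,7E)‑8‑iodo‑2,6‑dimethyloct‑7‑en‑1‑ylidene]‑4‑methoxy‑3‑methylfuran‑2(5H)‑one, via lithium 4-methoxy-3-methylfuran-2-olate 10 (not isolated), via lithium aldolate 11 (not isolated), via aldol mesylate 12 (not isolated)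
Conditions: LiN(i‑Pr)2 (LDA, 1.15 equiv), THF, −78 °C; 7 (1.0 equiv), −78 °C; MsCl (1.5 equiv), −78 → 0 °C; DBU (3 equiv), 0 °C → rt
Reagents that add atoms: none
Why: γ‑Deprotonation gives the 2‑oxidofuran whose C5 adds to the aldehyde (vinylogous aldol) at −78 °C faster than the α‑centre can epimerise, and mesylation/E1cB elimination gives the thermodynamically favoured Z‑ylidene (chain syn to the ring oxygen, away from OMe); the carbinol and C5 centres of 11 are destroyed again.

Step 7
Reactants: 14 (5‑chloropent‑1‑yn‑1‑yl)trimethylsilane; 15 3‑bromofuran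
Product: 18 3‑(pent‑4‑yn‑1‑yl)furan, via [5-(trimethylsilyl)pent-4-yn-1-yl]magnesium chloride 16 (not isolated), via trimethyl[5-(furan-3-yl)pent-1-yn-1-yl]silane 17 (not isolated)
Conditions: Mg, THF, 50 °C; 15, Pd(dppf)Cl2 (2 mol %), THF, 50 °C; then MeOH, K2CO3, rt
Reagents that add atoms: none
Why: Kumada–Corriu coupling of the primary alkyl Grignard reagent at the C–Br bond of 3‑bromofuran (dppf suppresses β‑hydride elimination), then base‑catalysed methanolysis of the alkynyl–Si bond in the same pot.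

Step 8
Reactants: 18 3‑(pent‑4‑yn‑1‑yl)furan; 13 (5Z)‑5‑[(2S,6S,7E)‑8‑iodo‑2,6‑dimethyloct‑7‑en‑1‑ylidene]‑4‑methoxy‑3‑methylfuran‑2(5H)‑one
Product: 20 (5Z)‑5‑[(2S,6S,7E,9E)‑13‑(furan‑3‑yl)‑2,6,10‑trimethyltrideca‑7,9‑dien‑1‑ylidene]‑4‑methoxy‑3‑methylfuran‑2(5H)‑one, via dimethyl[(1E)-5-(furan-3-yl)-2-methylpent-1-en-1-yl]alumane 19 (not isolated)
Conditions: Me3Al (2.5 equiv), Cp2ZrCl2 (0.25 equiv), CH2Cl2, 0 °C → rt; volatiles removed; then 13 (0.6 equiv), Pd(PPh3)4 (5 mol %), ZnCl2 (0.3 equiv), THF, rt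
Reagents that add atoms: trimethylaluminium, C[Al](C)C
Why: Zr‑catalysed carboalumination (Negishi) adds CH3 and Al syn across the terminal alkyne with Al at the terminus, giving only the E‑alkenylalane, which is cross‑coupled (Pd/Zn‑cocatalysed Negishi coupling) with the E‑alkenyl iodide with retention at both alkenes; the lactone and furan do not react with the alane in THF at rt.

Step 9
Reactants: 20 (5Z)‑5‑[(2S,6S,7E,9E)‑13‑(furan‑3‑yl)‑2,6,10‑trimethyltrideca‑7,9‑dien‑1‑ylidene]‑4‑methoxy‑3‑methylfuran‑2(5H)‑one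
Product: 22 (5Z)‑5‑[(2S,6S,7E,9E)‑13‑(furan‑3‑yl)‑2,6,10‑trimethyltrideca‑7,9‑dien‑1‑ylidene]‑4‑hydroxy‑3‑methylfuran‑2(5H)‑one (target), via lithium tetronate 21 (not isolated)
Conditions: LiCl (10 equiv), DMSO, 55 °C; then 0.5 M aq HCl to pH 3, 0 °C
Reagents that add atoms: none
Why: SN2 attack of chloride on the O‑methyl group of the vinylogous carbonate (Krapcho‑type dealkylation) releases the tetronate, a very good leaving group, under conditions that leave the furan, the diene, the Z‑ylidene and both stereocentres untouched.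

**Compound list**

1 | heptanedioyl dichloride | O=C(Cl)CCCCCC(=O)Cl | starting material
2 | N‑benzylaniline | C(Nc1ccccc1)c1ccccc1 | starting material
3 | 2,6‑dibromoheptanedioyl dichloride (stereoisomer mixture) | O=C(Cl)C(Br)CCCC(Br)C(=O)Cl | intermediate
4 | N1,N7‑dibenzyl‑2,6‑dibromo‑N1,N7‑diphenylheptanediamide (rac/meso mixture) | O=C(C(Br)CCCC(Br)C(=O)N(Cc1ccccc1)c1ccccc1)N(Cc1ccccc1)c1ccccc1 | intermediate
5 | (2S,6S)‑N1,N7‑dibenzyl‑2,6‑dimethyl‑N1,N7‑diphenylheptanediamide | C[C@@H](CCC[C@H](C)C(=O)N(Cc1ccccc1)c1ccccc1)C(=O)N(Cc1ccccc1)c1ccccc1 | intermediate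
6 | (2S,6S)‑2,6‑dimethylheptanedial | C[C@@H](CCC[C@H](C)C=O)C=O | intermediate
7 | (2S,6S,7E)‑8‑iodo‑2,6‑dimethyloct‑7‑enal | C[C@@H](CCC[C@H](C)/C=C/I)C=O | intermediate
8 | 3‑methyltetronic acid (4‑hydroxy‑3‑methylfuran‑2(5H)‑one) | CC1=C(O)COC1=O | starting material
9 | 4‑methoxy‑3‑methylfuran‑2(5H)‑one | CC1=C(OC)COC1=O | intermediate
10 | lithium 4‑methoxy‑3‑methylfuran‑2‑olate | [Li]OC1=C(C)C(OC)=CO1 | intermediate
11 | lithium alkoxide of 5‑[(2S,6S,7E)‑1‑hydroxy‑8‑iodo‑2,6‑dimethyloct‑7‑en‑1‑yl]‑4‑methoxy‑3‑methylfuran‑2(5H)‑one (epimer mixture at C5 and the carbinol carbon) | CC1=C(OC)C(C(O[Li])[C@@H](C)CCC[C@H](C)/C=C/I)OC1=O | intermediate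
12 | (2S,6S,7E)‑8‑iodo‑1‑(3‑methoxy‑4‑methyl‑5‑oxo‑2,5‑dihydrofuran‑2‑yl)‑2,6‑dimethyloct‑7‑en‑1‑yl methanesulfonate (epimer mixture) | CC1=C(OC)C(C(OS(C)(=O)=O)[C@@H](C)CCC[C@H](C)/C=C/I)OC1=O | intermediate
13 | (5Z)‑5‑[(2S,6S,7E)‑8‑iodo‑2,6‑dimethyloct‑7‑en‑1‑ylidene]‑4‑methoxy‑3‑methylfuran‑2(5H)‑one | CC1=C(OC)/C(=C/[C@@H](C)CCC[C@H](C)/C=C/I)OC1=O | intermediate
14 | (5‑chloropent‑1‑yn‑1‑yl)trimethylsilane | C[Si](C)(C)C#CCCCCl | starting material
15 | 3‑bromofuran | Brc1ccoc1 | starting material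
16 | [5‑(trimethylsilyl)pent‑4‑yn‑1‑yl]magnesium chloride | C[Si](C)(C)C#CCCC[Mg]Cl | intermediate
17 | trimethyl[5‑(furan‑3‑yl)pent‑1‑yn‑1‑yl]silane | C[Si](C)(C)C#CCCCc1ccoc1 | intermediate
18 | 3‑(pent‑4‑yn‑1‑yl)furan | C#CCCCc1ccoc1 | intermediate
19 | dimethyl[(1E)‑5‑(furan‑3‑yl)‑2‑methylpent‑1‑en‑1‑yl]alumane | C[Al](C)/C=C(\C)CCCc1ccoc1 | intermediate
20 | (5Z)‑5‑[(2S,6S,7E,9E)‑13‑(furan‑3‑yl)‑2,6,10‑trimethyltrideca‑7,9‑dien‑1‑ylidene]‑4‑methoxy‑3‑methylfuran‑2(5H)‑one | CC1=C(OC)/C(=C/[C@@H](C)CCC[C@H](C)/C=C/C=C(\C)CCCc2ccoc2)OC1=O | intermediate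
21 | lithium salt of the target (lithium tetronate) | CC1=C(O[Li])/C(=C/[C@@H](C)CCC[C@H](C)/C=C/C=C(\C)CCCc2ccoc2)OC1=O | intermediate
22 | (5Z)‑5‑[(2S,6S,7E,9E)‑13‑(furan‑3‑yl)‑2,6,10‑trimethyltrideca‑7,9‑dien‑1‑ylidene]‑4‑hydroxy‑3‑methylfuran‑2(5H)‑one | CC1=C(O)/C(=C/[C@@H](C)CCC[C@H](C)/C=C/C=C(\C)CCCc2ccoc2)OC1=O | target

**Step count and risks**

Total step count: 9. Longest linear sequence: 7 (steps 1, 2, 3, 4, 6, 8, 9).

Three steps most likely to fail:

Step 2 (two‑fold enantioconvergent methylation). The methyl nucleophile is untested in this catalyst system, so low ee per event, incomplete second coupling or hydrodebromination are possible. The meso diamide, with its 1,5‑related centres, may also be hard to separate. The fallback sets out from 2 and comes back at 5; it keeps the electrophilic α‑carbon but builds the chain bonds one at a time with the well‑precedented nucleophile class. 2 is acylated with 2‑bromopropanoyl bromide (pyridine, CH2Cl2) to racemic N‑benzyl‑2‑bromo‑N‑phenylpropanamide F1. Commercial (3‑bromopropoxy)(tert‑butyl)dimethylsilane and Zn dust (cat. I2, DMI, 70 °C) give {3‑[(tert‑butyldimethylsilyl)oxy]propyl}zinc bromide F2. F2 is coupled with F1 under NiCl2·glyme/i‑Pr‑Pybox (DMI/THF, 0 °C) to (2S)‑N‑benzyl‑5‑[(tert‑butyldimethylsilyl)oxy]‑2‑methyl‑N‑phenylpentanamide F3. The ligand enantiomer that gives S is used; it is expected to be the antipode of the one in step 2, because methyl and chain have exchanged roles. Ph3PBr2 (CH2Cl2, rt) converts the silyl ether directly into (2S)‑N‑benzyl‑5‑bromo‑2‑methyl‑N‑phenylpentanamide F4. Zn insertion (Zn, cat. I2, DMI, 70 °C) gives {(4S)‑5‑[benzyl(phenyl)amino]‑4‑methyl‑5‑oxopentyl}zinc bromide F5, and a second coupling with F1 under the same catalyst gives 5 after removal of the minor meso diamide.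

Step 4 (mono‑Takai olefination of the labile, volatile dial). Poor mono/bis control and losses of 6 are the danger. The fallback sets out from 5 and comes back at 7; it tells the two ends apart at the robust amide stage, so the free dial is never handled. 5 is reduced on one side only with Cp2Zr(H)Cl (1.1 equiv, THF, rt) to (2S,6S)‑N‑benzyl‑2,6‑dimethyl‑7‑oxo‑N‑phenylheptanamide F6, and unreacted 5 is recovered and recycled. Takai olefination (CHI3, CrCl2, THF/dioxane, 0 °C) then gives (2S,6S,7E)‑N‑benzyl‑8‑iodo‑2,6‑dimethyl‑N‑phenyloct‑7‑enamide F7, and a second Cp2Zr(H)Cl reduction (1.3 equiv, THF, rt) gives 7.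

Step 8 (alkenylalane coupling next to the electrophilic ylidene lactone). Me3Al residues may attack the tetronate, and the β,β‑disubstituted alkenylalane may transmetalate slowly. The fallback sets out from 18 and comes back at 20; it replaces the alane by an isolable boronate and a Suzuki–Miyaura coupling. 19, made from 18 as in step 8, is quenched with 2‑methoxy‑4,4,5,5‑tetramethyl‑1,3,2‑dioxaborolane to give 2‑[(1E)‑5‑(furan‑3‑yl)‑2‑methylpent‑1‑en‑1‑yl]‑4,4,5,5‑tetramethyl‑1,3,2‑dioxaborolane F8, which is purified free of aluminium. F8 is then coupled with 13 (Pd(dppf)Cl2, K3PO4, THF/H2O, rt) to give 20.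

Further compounds

F1 | step 2 | racemic N‑benzyl‑2‑bromo‑N‑phenylpropanamide | CC(Br)C(=O)N(Cc1ccccc1)c1ccccc1
F2 | step 2 | {3‑[(tert‑butyldimethylsilyl)oxy]propyl}zinc bromide | CC(C)(C)[Si](C)(C)OCCC[Zn]Br
F3 | step 2 | (2S)‑N‑benzyl‑5‑[(tert‑butyldimethylsilyl)oxy]‑2‑methyl‑N‑phenylpentanamide | C[C@@H](CCCO[Si](C)(C)C(C)(C)C)C(=O)N(Cc1ccccc1)c1ccccc1
F4 | step 2 | (2S)‑N‑benzyl‑5‑bromo‑2‑methyl‑N‑phenylpentanamide | C[C@@H](CCCBr)C(=O)N(Cc1ccccc1)c1ccccc1
F5 | step 2 | {(4S)‑5‑[benzyl(phenyl)amino]‑4‑methyl‑5‑oxopentyl}zinc bromide | C[C@@H](CCC[Zn]Br)C(=O)N(Cc1ccccc1)c1ccccc1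
F6 | step 4 | (2S,6S)‑N‑benzyl‑2,6‑dimethyl‑7‑oxo‑N‑phenylheptanamide | C[C@@H](CCC[C@H](C)C=O)C(=O)N(Cc1ccccc1)c1ccccc1
F7 | step 4 | (2S,6S,7E)‑N‑benzyl‑8‑iodo‑2,6‑dimethyl‑N‑phenyloct‑7‑enamide | C[C@@H](CCC[C@H](C)/C=C/I)C(=O)N(Cc1ccccc1)c1ccccc1
F8 | step 8 | 2‑[(1E)‑5‑(furan‑3‑yl)‑2‑methylpent‑1‑en‑1‑yl]‑4,4,5,5‑tetramethyl‑1,3,2‑dioxaborolane | CC1(C)OB(/C=C(\C)CCCc2ccoc2)OC1(C)C
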